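**Plan**

- Retrosynthesis: the butanoate C–O bond is cut first, then both aryl–carbonyl bonds (C1–C8a and C4–C4a) at once. This leaves 1,4-benzoquinone and a 3-substituted 2,5-bis(silyloxy)furan, the double silyl enol ether of a succinic anhydride. The anhydride is traced back to an aldol reaction between a succinate imide and 4-methylpent-3-enal.
- Enabling feature: C1 and C4 flank C2=C3 as a four-carbon succinic/maleic unit at the carboxyl oxidation level, and the dihydroxybenzene ring (C4a, C5–C8, C8a) is the double enol of a benzoquinone ene-dione. Naphthazarin is therefore the aromatic tautomer of the 4a,8a-dihydronaphthalene-1,4,5,8-tetraone that a [4+2] addition of these two halves delivers, with C4a–C8a being one C=C of the quinone.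
- Forward order: the side chain is built acyclic; the anhydride ring and then the furan (temporary oxygen bridge, silyl activating groups) are formed; the carbocycle C1–C4/C4a/C8a is closed by the cycloaddition; the bridge and silyl groups are expelled and the benzenoid ring arises by tautomerisation; the butanoate is put on last.
- Stereochemistry: the single (R) carbinol centre comes from a boron syn-aldol reaction under control of (S)-4-benzyl-1,3-oxazolidin-2-one. The neighbouring α-centre is erased when the furan forms.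
- The side-chain oxygen travels as a silyl ether, not as the butanoate, because a β-acyloxy group would be lost by elimination from the electron-rich furan.

Key step: step 9

Remark: 1, 3, 4, 16 and 20 are taken as commercial. The configuration written for the ring carbon of 8–14 is of no consequence, since that carbon becomes trigonal in step 8.

**Route**

Step 1
Reactants: 1 4-methylpent-3-en-1-ol
Product: 2 4-methylpent-3-enal
Conditions: Dess–Martin periodinane, pyridine, CH2Cl2, 0 °C → rt; solution used at once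
Reagents that add atoms: none
Why: Dess–Martin oxidation of a primary alcohol stops at the aldehyde, and the buffered non-aqueous medium should keep the β,γ-double bond from moving into conjugation.

Step 2
Reactants: 3 4-tert-butoxy-4-oxobutanoic acid; 4 (S)-4-benzyl-1,3-oxazolidin-2-one
Product: 6 tert-butyl 4-[(4S)-4-benzyl-2-oxo-1,3-oxazolidin-3-yl]-4-oxobutanoate, via mixed pivalic anhydride 5 (not isolated)
Conditions: PivCl, Et3N, THF, −20 °C; then 4, LiCl, −20 °C → rt
Reagents that add atoms: none
Why: N-acylation of an oxazolidinone through a mixed anhydride, in which the LiCl/Et3N-activated oxazolidinone attacks the unhindered succinyl carbonyl and not the pivaloyl one.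

Step 3
Reactants: 6 tert-butyl 4-[(4S)-4-benzyl-2-oxo-1,3-oxazolidin-3-yl]-4-oxobutanoate; 2 4-methylpent-3-enal
Product: 8 (4S)-4-benzyl-3-[(2S,3R)-2-(2-tert-butoxy-2-oxoethyl)-3-hydroxy-6-methylhept-5-enoyl]-1,3-oxazolidin-2-one, via dibutylboron enolate 7 (not isolated)
Conditions: Bu2BOTf, iPr2NEt, CH2Cl2, −78 → 0 °C; then 2, −78 → 0 °C; pH 7 buffer, MeOH, H2O2, 0 °C
Reagents that add atoms: none
Why: Evans syn-aldol reaction, in which only the imide is enolised to the (Z)-boron enolate and the chair Zimmerman–Traxler transition state with the benzyl group of the (S)-auxiliary shielding one enolate face should give the (2S,3R) adduct, i.e. the (R) carbinol centre of the target, while the tert-butyl ester is too hindered to lactonise.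

Step 4
Reactants: 8 (4S)-4-benzyl-3-[(2S,3R)-2-(2-tert-butoxy-2-oxoethyl)-3-hydroxy-6-methylhept-5-enoyl]-1,3-oxazolidin-2-one
Product: 9 (4S)-4-benzyl-3-[(2S,3R)-2-(2-tert-butoxy-2-oxoethyl)-3-(tert-butyldimethylsilyloxy)-6-methylhept-5-enoyl]-1,3-oxazolidin-2-one
Conditions: TBSOTf, 2,6-lutidine, CH2Cl2, −78 → 0 °C
Reagents that add atoms: tert-butyldimethylsilyl triflate, CC(C)(C)[Si](C)(C)OS(=O)(=O)C(F)(F)F
Why: Silylation of a secondary alcohol with a silyl triflate and a hindered base, which blocks retro-aldol cleavage and installs a poor leaving group that should survive the later enolisations next to it.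

Step 5
Reactants: 9 (4S)-4-benzyl-3-[(2S,3R)-2-(2-tert-butoxy-2-oxoethyl)-3-(tert-butyldimethylsilyloxy)-6-methylhept-5-enoyl]-1,3-oxazolidin-2-one
Product: 11 (2S,3R)-2-(2-tert-butoxy-2-oxoethyl)-3-(tert-butyldimethylsilyloxy)-6-methylhept-5-enoic acid, via peroxy acid 10 (not isolated)
Conditions: LiOH, H2O2, THF/H2O, 0 °C; then Na2SO3; HCl to pH 3
Reagents that add atoms: hydrogen peroxide (as LiOOH), OO
Why: Hydroperoxide cleavage of an N-acyloxazolidinone attacks the exocyclic carbonyl selectively, the peroxy acid is reduced by sulfite, and the tert-butyl ester, silyl ether and alkene are inert to these conditions.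

Step 6
Reactants: 11 (2S,3R)-2-(2-tert-butoxy-2-oxoethyl)-3-(tert-butyldimethylsilyloxy)-6-methylhept-5-enoic acid
Product: 13 (2S)-2-[(1R)-1-(tert-butyldimethylsilyloxy)-4-methylpent-3-enyl]butanedioic acid, via bis(trimethylsilyl) ester 12 (not isolated)
Conditions: Me3SiOTf, 2,6-lutidine, CH2Cl2, 0 °C → rt; then H2O/THF
Reagents that add atoms: none
Why: Silyl-triflate cleavage of a tert-butyl ester (loss of 2-methylpropene to give the silyl ester, then hydrolysis) needs no protic acid, so the secondary silyl ether and the trisubstituted alkene should be untouched.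

Step 7
Reactants: 13 (2S)-2-[(1R)-1-(tert-butyldimethylsilyloxy)-4-methylpent-3-enyl]butanedioic acid
Product: 14 (3S)-3-[(1R)-1-(tert-butyldimethylsilyloxy)-4-methylpent-3-enyl]oxolane-2,5-dione
Conditions: DCC, CH2Cl2, 0 °C → rt; filtration
Reagents that add atoms: none
Why: Carbodiimide dehydration of a 1,4-diacid closes the five-membered cyclic anhydride under neutral conditions by attack of the second carboxyl on the O-acylisourea.

Step 8
Reactants: 14 (3S)-3-[(1R)-1-(tert-butyldimethylsilyloxy)-4-methylpent-3-enyl]oxolane-2,5-dione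
Product: 15 2,5-bis(tert-butyldimethylsilyloxy)-3-[(1R)-1-(tert-butyldimethylsilyloxy)-4-methylpent-3-enyl]furan
Conditions: TBSOTf, Et3N, Et2O, 0 °C → rt; used crude under argon
Reagents that add atoms: tert-butyldimethylsilyl triflate, CC(C)(C)[Si](C)(C)OS(=O)(=O)C(F)(F)F
Why: Soft enolisation of a cyclic anhydride with a silyl triflate and a tertiary amine silylates both carbonyl oxygens, the second enolisation being driven by aromatisation to the furan; the ring stereocentre is erased, whereas the carbinol centre has no acidic hydrogen and keeps its (R) configuration.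

Step 9
Reactants: 15 2,5-bis(tert-butyldimethylsilyloxy)-3-[(1R)-1-(tert-butyldimethylsilyloxy)-4-methylpent-3-enyl]furan; 16 1,4-benzoquinone
Product: 19 shikonin [5,8-dihydroxy-2-[(1R)-1-hydroxy-4-methylpent-3-enyl]naphthalene-1,4-dione], via bridged cycloadduct 17 (not isolated), via shikonin silyl ether 18 (not isolated)
Conditions: 16 (1 equiv), CH2Cl2, −20 °C → rt, dark; then HF·pyridine, pyridine, THF, 0 °C → rt
Reagents that add atoms: none
Why: The electron-rich diene 15, held s-cis by the furan ring, should add across one C=C of the electron-poor dienophile 16 in a normal-demand Diels–Alder reaction that joins the oxygen-bearing furan carbons C2 and C5 to two adjacent quinone carbons; fluoride then removes the two bridgehead silyl groups, the oxygen bridge opens to the two quinone carbonyls, the 4a,8a-dihydro-1,4,5,8-tetraone so formed tautomerises to the aromatic naphthazarin, and the same reagent frees the side-chain alcohol. The closest known reaction type is the Diels–Alder reaction of 2,5-bis(trialkylsilyloxy)furans with activated alkenes and alkynes, which gives hydroquinones and quinones once the silyl groups are lost. The one ring that is closed is the six-membered carbocycle C1–C2–C3–C4–C4a–C8a, by an intermolecular suprafacial [4+2] cycloaddition and not by cyclisation of a chain, and the temporary oxygen bridge is expelled afterwards. The four stereocentres of the adduct (two bridgeheads, two ring-fusion carbons) are erased on collapse and aromatisation, so neither facial nor endo/exo control is needed, and the carbinol centre lies outside the reacting system and is not touched. The step needs periselectivity for [4+2] addition at furan C2/C5 over Mukaiyama–Michael attack through C3/C4, which the locked s-cis diene, the absence of any Lewis acid and the non-polar solvent should secure; no regiochemical question arises, because 16 is symmetrical and the two rings of naphthazarin interconvert by tautomerism.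

Step 10
Reactants: 19 shikonin; 20 butanoic acid
Product: 21 butylshikonin [(1R)-1-(5,8-dihydroxy-1,4-dioxo-1,4-dihydronaphthalen-2-yl)-4-methylpent-3-enyl butanoate]
Conditions: DCC, DMAP (cat.), CH2Cl2, 0 °C → rt
Reagents that add atoms: none
Why: Steglich esterification should acylate only the secondary side-chain alcohol, because the two peri hydroxyls are tied up in hydrogen bonds to the quinone carbonyls, and the C–O bond at the stereocentre is not broken, so the (R) configuration is retained.

**Compound list**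

1 | 4-methylpent-3-en-1-ol | CC(C)=CCCO | starting material
2 | 4-methylpent-3-enal | CC(C)=CCC=O | intermediate
3 | 4-tert-butoxy-4-oxobutanoic acid (mono-tert-butyl succinate) | CC(C)(C)OC(=O)CCC(=O)O | starting material
4 | (S)-4-benzyl-1,3-oxazolidin-2-one | O=C1N[C@@H](Cc2ccccc2)CO1 | starting material
5 | 4-tert-butoxy-4-oxobutanoic pivalic anhydride (mixed anhydride) | CC(C)(C)OC(=O)CCC(=O)OC(=O)C(C)(C)C | intermediate
6 | tert-butyl 4-[(4S)-4-benzyl-2-oxo-1,3-oxazolidin-3-yl]-4-oxobutanoate | CC(C)(C)OC(=O)CCC(=O)N1[C@@H](Cc2ccccc2)COC1=O | intermediate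
7 | dibutylboron (Z)-enolate of 6 | CCCCB(CCCC)O/C(=C\CC(=O)OC(C)(C)C)N1[C@@H](Cc2ccccc2)COC1=O | intermediate
8 | (4S)-4-benzyl-3-[(2S,3R)-2-(2-tert-butoxy-2-oxoethyl)-3-hydroxy-6-methylhept-5-enoyl]-1,3-oxazolidin-2-one | CC(C)=CC[C@@H](O)[C@H](CC(=O)OC(C)(C)C)C(=O)N1[C@@H](Cc2ccccc2)COC1=O | intermediate
9 | (4S)-4-benzyl-3-[(2S,3R)-2-(2-tert-butoxy-2-oxoethyl)-3-(tert-butyldimethylsilyloxy)-6-methylhept-5-enoyl]-1,3-oxazolidin-2-one | CC(C)=CC[C@@H](O[Si](C)(C)C(C)(C)C)[C@H](CC(=O)OC(C)(C)C)C(=O)N1[C@@H](Cc2ccccc2)COC1=O | intermediate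
10 | (2S,3R)-2-(2-tert-butoxy-2-oxoethyl)-3-(tert-butyldimethylsilyloxy)-6-methylhept-5-eneperoxoic acid | CC(C)=CC[C@@H](O[Si](C)(C)C(C)(C)C)[C@H](CC(=O)OC(C)(C)C)C(=O)OO | intermediate
11 | (2S,3R)-2-(2-tert-butoxy-2-oxoethyl)-3-(tert-butyldimethylsilyloxy)-6-methylhept-5-enoic acid | CC(C)=CC[C@@H](O[Si](C)(C)C(C)(C)C)[C@H](CC(=O)OC(C)(C)C)C(=O)O | intermediate
12 | bis(trimethylsilyl) (2S)-2-[(1R)-1-(tert-butyldimethylsilyloxy)-4-methylpent-3-enyl]butanedioate | CC(C)=CC[C@@H](O[Si](C)(C)C(C)(C)C)[C@H](CC(=O)O[Si](C)(C)C)C(=O)O[Si](C)(C)C | intermediate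
13 | (2S)-2-[(1R)-1-(tert-butyldimethylsilyloxy)-4-methylpent-3-enyl]butanedioic acid | CC(C)=CC[C@@H](O[Si](C)(C)C(C)(C)C)[C@H](CC(=O)O)C(=O)O | intermediate
14 | (3S)-3-[(1R)-1-(tert-butyldimethylsilyloxy)-4-methylpent-3-enyl]oxolane-2,5-dione | CC(C)=CC[C@@H](O[Si](C)(C)C(C)(C)C)[C@@H]1CC(=O)OC1=O | intermediate
15 | 2,5-bis(tert-butyldimethylsilyloxy)-3-[(1R)-1-(tert-butyldimethylsilyloxy)-4-methylpent-3-enyl]furan | CC(C)=CC[C@@H](O[Si](C)(C)C(C)(C)C)c1cc(O[Si](C)(C)C(C)(C)C)oc1O[Si](C)(C)C(C)(C)C | intermediate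
16 | 1,4-benzoquinone | O=C1C=CC(=O)C=C1 | starting material
17 | 1,4-bis(tert-butyldimethylsilyloxy)-2-[(1R)-1-(tert-butyldimethylsilyloxy)-4-methylpent-3-enyl]-1,4-epoxy-1,4,4a,8a-tetrahydronaphthalene-5,8-dione (mixture of ring diastereomers) | O=C1C=CC(=O)C2C1C3(O[Si](C)(C)C(C)(C)C)C=C([C@@H](CC=C(C)C)O[Si](C)(C)C(C)(C)C)C2(O[Si](C)(C)C(C)(C)C)O3 | intermediate
18 | 5,8-dihydroxy-2-[(1R)-1-(tert-butyldimethylsilyloxy)-4-methylpent-3-enyl]naphthalene-1,4-dione (shikonin silyl ether) | CC(C)=CC[C@@H](O[Si](C)(C)C(C)(C)C)C1=CC(=O)c2c(O)ccc(O)c2C1=O | intermediate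
19 | shikonin, 5,8-dihydroxy-2-[(1R)-1-hydroxy-4-methylpent-3-enyl]naphthalene-1,4-dione | CC(C)=CC[C@@H](O)C1=CC(=O)c2c(O)ccc(O)c2C1=O | intermediate
20 | butanoic acid | CCCC(=O)O | starting material
21 | butylshikonin, (1R)-1-(5,8-dihydroxy-1,4-dioxo-1,4-dihydronaphthalen-2-yl)-4-methylpent-3-enyl butanoate | CCCC(=O)O[C@H](CC=C(C)C)C1=CC(=O)c2c(O)ccc(O)c2C1=O | target

**Step count and risks**

Total step count: 10. Longest linear sequence: 9 steps (steps 1 and 3–10 from 1, or steps 2–10 from 3 and 4).

Steps most likely to fail: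

Step 9. The silyl ketene acetal carbons C3/C4 of 15 may attack 16 in a Mukaiyama–Michael sense, or electron transfer to the quinone may only dehydrogenate the furan, so that the carbocycle is not closed. The fallback sets out from 15 and 16 and comes back at 19; it replaces the quinone by an aryne, which has no conjugate-addition pathway. Bromine is added to 16 to give 5,6-dibromocyclohex-2-ene-1,4-dione F1, which enolises under HBr to 2,3-dibromobenzene-1,4-diol F2. Silylation (iPr3SiOTf, 2,6-lutidine) gives 2,3-dibromo-1,4-bis(triisopropylsilyloxy)benzene F3. Treatment with n-BuLi at −78 °C in the presence of 15 generates 3,6-bis(triisopropylsilyloxy)benzyne F4, whose Diels–Alder reaction with the furan should give the 1,4-epoxy-1,4-dihydronaphthalene F5. HF·pyridine then removes all five silyl groups, the bridge opens to the quinone, and 19 is reached.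

Step 8. The second enolisation at the hindered ring carbon may stay incomplete, silanolate may be lost by β-elimination, or the furan-bound carbinol carbon may ionise under the silyl triflate and lose its configuration; the product also reverts to the anhydride with traces of water. The fallback sets out from 13 and comes back at 19; it uses an acyclic diene made by kinetic deprotonation of a bench-stable diester. Esterification of 13 (Me3SiCHN2, MeOH) gives dimethyl (2S)-2-[(1R)-1-(tert-butyldimethylsilyloxy)-4-methylpent-3-enyl]butanedioate F6. Double deprotonation with LiN(iPr)2 in the presence of Me3SiCl (THF, −78 °C) gives the 1,4-dimethoxy-1,4-bis(trimethylsilyloxy)buta-1,3-diene F7. Its Diels–Alder reaction with 16 should give the bis-ketal cycloadduct F8, which with HF·pyridine loses methanol and the silyl groups and tautomerises to 19.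

Step 3. The β,γ-unsaturated aldehyde 2 may isomerise into conjugation or condense with itself before it meets the boron enolate, which would lower conversion. The fallback sets out from 6 and comes back at 9; it makes the trisubstituted alkene last, so that 2 and step 1 are not needed. The same boron aldol reaction of 6 with commercial 3-(benzyloxy)propanal gives (4S)-4-benzyl-3-[(2S,3R)-5-(benzyloxy)-2-(2-tert-butoxy-2-oxoethyl)-3-hydroxypentanoyl]-1,3-oxazolidin-2-one F9. Silylation (TBSOTf, 2,6-lutidine) gives the silyl ether F10, and hydrogenolysis (H2, palladium on carbon, Pd/C) gives the primary alcohol F11. Dess–Martin oxidation gives the aldehyde F12, and a Wittig reaction with isopropylidenetriphenylphosphorane (from isopropyltriphenylphosphonium iodide and n-BuLi) gives 9.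

**Further compounds**

F1 | step 9 | 5,6-dibromocyclohex-2-ene-1,4-dione | O=C1C=CC(=O)C(Br)C1Br
F2 | step 9 | 2,3-dibromobenzene-1,4-diol | Oc1ccc(O)c(Br)c1Br
F3 | step 9 | 2,3-dibromo-1,4-bis(triisopropylsilyloxy)benzene | CC(C)[Si](Oc1ccc(O[Si](C(C)C)(C(C)C)C(C)C)c(Br)c1Br)(C(C)C)C(C)C
F4 | step 9 | 3,6-bis(triisopropylsilyloxy)benzyne | CC(C)[Si](OC1=CC=C(O[Si](C(C)C)(C(C)C)C(C)C)C#C1)(C(C)C)C(C)C
F5 | step 9 | 1,4-bis(tert-butyldimethylsilyloxy)-2-[(1R)-1-(tert-butyldimethylsilyloxy)-4-methylpent-3-enyl]-5,8-bis(triisopropylsilyloxy)-1,4-epoxy-1,4-dihydronaphthalene | CC(C)=CC[C@@H](O[Si](C)(C)C(C)(C)C)C1=CC2(O[Si](C)(C)C(C)(C)C)OC1(O[Si](C)(C)C(C)(C)C)c1c(O[Si](C(C)C)(C(C)C)C(C)C)ccc(O[Si](C(C)C)(C(C)C)C(C)C)c12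
F6 | step 8 | dimethyl (2S)-2-[(1R)-1-(tert-butyldimethylsilyloxy)-4-methylpent-3-enyl]butanedioate | CC(C)=CC[C@@H](O[Si](C)(C)C(C)(C)C)[C@H](CC(=O)OC)C(=O)OC
F7 | step 8 | 1,4-dimethoxy-1,4-bis(trimethylsilyloxy)-2-[(1R)-1-(tert-butyldimethylsilyloxy)-4-methylpent-3-enyl]buta-1,3-diene | COC(O[Si](C)(C)C)=CC(=C(OC)O[Si](C)(C)C)[C@@H](CC=C(C)C)O[Si](C)(C)C(C)(C)C
F8 | step 8 | 1,4-dimethoxy-1,4-bis(trimethylsilyloxy)-2-[(1R)-1-(tert-butyldimethylsilyloxy)-4-methylpent-3-enyl]-1,4,4a,8a-tetrahydronaphthalene-5,8-dione | O=C1C=CC(=O)C2C1C(OC)(O[Si](C)(C)C)C=C([C@@H](CC=C(C)C)O[Si](C)(C)C(C)(C)C)C2(OC)O[Si](C)(C)C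
F9 | step 3 | (4S)-4-benzyl-3-[(2S,3R)-5-(benzyloxy)-2-(2-tert-butoxy-2-oxoethyl)-3-hydroxypentanoyl]-1,3-oxazolidin-2-one | c1ccccc1COCC[C@@H](O)[C@H](CC(=O)OC(C)(C)C)C(=O)N1[C@@H](Cc2ccccc2)COC1=O
F10 | step 3 | (4S)-4-benzyl-3-[(2S,3R)-5-(benzyloxy)-2-(2-tert-butoxy-2-oxoethyl)-3-(tert-butyldimethylsilyloxy)pentanoyl]-1,3-oxazolidin-2-one | c1ccccc1COCC[C@@H](O[Si](C)(C)C(C)(C)C)[C@H](CC(=O)OC(C)(C)C)C(=O)N1[C@@H](Cc2ccccc2)COC1=O
F11 | step 3 | (4S)-4-benzyl-3-[(2S,3R)-2-(2-tert-butoxy-2-oxoethyl)-3-(tert-butyldimethylsilyloxy)-5-hydroxypentanoyl]-1,3-oxazolidin-2-one | OCC[C@@H](O[Si](C)(C)C(C)(C)C)[C@H](CC(=O)OC(C)(C)C)C(=O)N1[C@@H](Cc2ccccc2)COC1=O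
F12 | step 3 | (4S)-4-benzyl-3-[(2S,3R)-2-(2-tert-butoxy-2-oxoethyl)-3-(tert-butyldimethylsilyloxy)-5-oxopentanoyl]-1,3-oxazolidin-2-one | O=CC[C@@H](O[Si](C)(C)C(C)(C)C)[C@H](CC(=O)OC(C)(C)C)C(=O)N1[C@@H](Cc2ccccc2)COC1=O
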